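The numbers in the tables were generated by integration from invented constants; the scatter is artificial.

If a fitted rate law came back for this flask with a tidy order in every species, we would still ask first how much of the catalyst is held on the substrate when the rate is taken.

| flask | substrate | coupling partner | free catalyst | remark |
|---|---|---|---|---|
| east | 0.10 M | 0.21 M | 10 mM | run made earlier |
| west | 0.10 M | 0.33 M | 10 mM | run made earlier |
| flask | 0.10 M | 0.150 M | 10 mM |  |

| run | time / h | target / % | substrate / % |
|---|---|---|---|
| east | 0.833 | 41 | 54 |
| east | 1.33 | 48 | 48 |
| east | 2.50 | 49 | 48 |
| east | 5.00 | 49 | 42 |
| east | 10.0 | 55 | 46 |
| west | 2.00 | 59 | 33 |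
| west | 4.00 | 61 | 33 |
| west | 6.00 | 64 | 36 |
| west | 8.00 | 62 | 34 |
| west | 10.0 | 58 | 35 |

(readings scatter by 2 percentage points)

* apparent order in free catalyst when 20 % of the substrate are converted (percent change of the rate of making target for one percent more free catalyst charged)
* factor on the rate of making target when 20 % of the substrate are converted if coupling partner is charged twice over

- what is bound to the catalyst counts as converted
- no earlier run changes the charge of free catalyst; that part of a forecast is a guess

We climb the ladder in the east run. First comes the uptake onto the catalyst: by 0.833 h, substrate and target together already fall 5 percentage points short of the charge. Second comes the target, whose 41 % at that reading is less than the plateau of 51.0 % read from its later readings, which gives a relaxation time near 0.511 h. Last comes the plateau, which the readings stay near out to 10.0 h, much longer than that time.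

Over all readings of both runs, the shortfall averages 4.5 points of the substrate charged. Dividing that shortfall by the catalyst charged gives the bound share of the catalyst, which reads 45.0 %, with 2 points of scatter on each value behind it.

Suppose this bound catalyst carries the partner, the remainder waits for it, and the share read in the east and west runs carries over to this flask at 20 % conversion. The order in partner is then one minus the bound share, and our reckoning for doubling the partner in this flask gives 1.46. No run changes the catalyst charge, so our order in free catalyst is a guess of 1.

The forecast gives 1 and 2.2, noting that “Saturation can't be excluded because the kinetics are sparse”.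

The flask gives an order of 0.69 and a factor of 1.31, which is less than our 1.46.

    substrate + free catalyst ⇌ catalyst intermediate A (K = 12.0 M⁻¹, k = 6.17 M⁻¹ min⁻¹)
    catalyst intermediate B ⇌ free catalyst + target (K = 0.0580 M, k = 3.75 min⁻¹)
    coupling partner + catalyst intermediate A ⇌ catalyst intermediate B (K = 10.0 M⁻¹, k = 56.5 M⁻¹ min⁻¹)
    2 free catalyst ⇌ resting dimer, settled at all times (K = 191 M⁻¹)

At 0.800 h the resting dimer, a resting state of the catalyst, holds 34.1 % of the catalyst charged. Used once more, the bound share predicts a shortfall of 4.5 points of the substrate charged in this flask, and at 8.00 h the flask shows 3.9 points. At that time catalyst intermediates A and B together hold 39.4 % of the catalyst charged.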